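**Retrosynthetic overview** (benzofuranone locants of the target: O1, C2 lactone carbonyl, C3, C3a quaternary, C4, C5 ketone, C6, C7, C7a)
1. The C6=C7 double bond is taken back to the saturated C5 ketone; desaturation can only occur toward C6–C7 because C4 lies next to the quaternary C3a.
2. Key disconnection: C3a–C4 and C6–C7 together, by a catalytic asymmetric double Michael (1,6 then 1,4) [3+3] annulation of dimethyl 3-oxopentanedioate (C4–C5–C6; its esters are removed afterwards) with achiral 4-farnesyl-5-methylidenefuran-2(5H)-one.
3. Enabling feature: the γ-lactone O1–C2(=O)–C3 bridges C7a and C3a. As a butenolide with exocyclic C7 it is one cross-conjugated dienoate O=C2–C3=C3a–C7a=C7, electrophilic at C7 and at C3a, and its aromatic 2-furanol tautomer makes C7a stereolabile, so a mixture of C7a isomers can funnel into one cis-fused product.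
4. The ylidene butenolide comes from singlet-oxygen dearomatisation of 3-farnesyl-2-methylfuran (furan CH3 = C7, furan C2 = C7a, furan C3 = C3a, furan C5 = C2), made from 3-bromo-2-methylfuran and (2E,6E)-farnesyl bromide.
5. Ring order: the furan (later lactone) ring is bought and oxidised first; the carbocycle is closed onto it in the key step.

Key step: step 4

Remarks: farnesyl = (2E,6E)-3,7,11-trimethyldodeca-2,6,10-trien-1-yl; target locants are used for all intermediates. Catalyst of step 4: 3-{[3,5-bis(trifluoromethyl)phenyl]amino}-4-[(6′-methoxycinchonan-9-yl)amino]cyclobut-3-ene-1,2-dione (quinidine- or quinine-derived amine–squaramide, 9-epi series). The sense of induction of this catalyst cannot be predicted with certainty and is to be established on the first run.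

**Step 1**
Reactants: 1 (2E,6E)-farnesyl bromide; 2 3-bromo-2-methylfuran
Product: 4 3-farnesyl-2-methylfuran, via 2-methyl-3-furyllithium 3 (not isolated)
Conditions: 2, n-BuLi, THF, −78 °C; then 1, −78 → 0 °C
Reagents that add atoms: none
Why: Bromine–lithium exchange gives the 3-furyllithium, which is configurationally and positionally stable at −78 °C, and its SN2 alkylation by the primary allylic bromide (the trisubstituted γ-carbon disfavours SN2′) attaches the intact (2E,6E)-chain next to the methyl-bearing carbon; no stereocentre is formed.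

**Step 2**
Reactants: 4 3-farnesyl-2-methylfuran
Product: 6 4-farnesyl-5-hydroxy-5-methylfuran-2(5H)-one (racemic hemiketal), via furan endoperoxide 5 (not isolated)
Conditions: O2, hν (visible light), meso-tetraphenylporphyrin (cat.), i-Pr2NEt, CH2Cl2, −78 °C
Reagents that add atoms: dioxygen, O=O
Why: Singlet oxygen adds across the furan 2,5-positions in a [4+2] cycloaddition that is expected to be much faster than the ene reaction of the trisubstituted chain alkenes at −78 °C, and the amine base then removes the only bridgehead hydrogen (Kornblum–DeLaMare fragmentation), which puts the lactone carbonyl at the former unsubstituted α-carbon and leaves a racemic hemiketal (removed in step 3) at the methyl-bearing carbon: an oxidative dearomatisation of the furan to the γ-hydroxybutenolide.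

**Step 3**
Reactants: 6 4-farnesyl-5-hydroxy-5-methylfuran-2(5H)-one
Product: 8 4-farnesyl-5-methylidenefuran-2(5H)-one, via hemiketal trifluoroacetate 7 (not isolated)
Conditions: (CF3CO)2O, Et3N, CH2Cl2, −20 → 0 °C; product used at once
Reagents that add atoms: none
Why: The hemiketal hydroxyl is trifluoroacetylated and leaves from the acyloxy-stabilised oxocarbenium ion (E1-type dehydration of a γ-hydroxybutenolide to a γ-ylidenebutenolide), Et3N removing a proton from the methyl group, the only β-position that bears hydrogen, so the exocyclic C7a=C7 double bond results and no stereocentre remains.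

**Step 4**
Reactants: 8 4-farnesyl-5-methylidenefuran-2(5H)-one; 9 dimethyl 3-oxopentanedioate
Product: 12 dimethyl (3aS,7aR)-3a-farnesyl-2,5-dioxooctahydro-1-benzofuran-4,6-dicarboxylate (C4/C6 epimers), via furanol 1,6-adduct 10 (not isolated), via racemising butenolide 11 (not isolated)
Conditions: quinidine- or quinine-derived amine–squaramide catalyst (10 mol%; pseudoenantiomer chosen for the 3aS,7aR configuration of 12), 9 (1.5 equiv), toluene, 0 °C → rt, slow addition of 8
Reagents that add atoms: none
Why: Proposed new method: an organocatalytic tandem 1,6-/1,4-Michael [3+3] annulation run as a dynamic kinetic resolution, whose closest known reaction types are the amine–squaramide-catalysed Michael addition of 1,3-dicarbonyl compounds, the 1,6-addition of soft nucleophiles to the exocyclic carbon of γ-ylidenebutenolides, the base-mediated intramolecular Michael addition of β-keto esters to butenolides, and the amine-mediated γ-proton transfer of butenolides through their 2-furanol form. The quinuclidine nitrogen deprotonates 9, whose first α-carbon (C6) adds to the unhindered exocyclic C7 of the dienoate O=C2–C3=C3a–C7a=C7 (1,6-addition is preferred over 1,4-addition at the fully substituted C3a) to give the aromatic 2-furanol 10, which is protonated at C7a to the racemic butenolide 11. The second α-carbon (C4) then closes the carbocycle by a 6-exo-trig Michael addition onto C3a, which creates the quaternary centre, and protonation at C3 gives 12; the lactone ring is already present and no other ring is closed. Because C4 is delivered through the C7 tether it can reach only the face of C3a that carries C7, so the ring fusion is necessarily cis and the configuration at C3a is tied to that at C7a. The enantiomers of 11 interconvert through achiral 10 under the amine base, while the squaramide N–H groups bind the lactone carbonyl and the ammonium-bound enolate attacks inside the chiral pocket, so the catalyst is meant to cyclise only the (7aR)-enantiomer (Curtin–Hammett funnel to the spatial arrangement of the target, 3aS,7aR by the CIP rules in 12); ring closure should be irreversible here because the retro-Michael reaction would need deprotonation at C3, α to the lactone. The step also needs C- over O-cyclisation (the C-adduct is the thermodynamic product) and mono-addition (excess 9, slow addition of 8), and the ester-bearing centres C4 and C6 are epimerisable and are lost in step 5.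

**Step 5**
Reactants: 12 dimethyl (3aS,7aR)-3a-farnesyl-2,5-dioxooctahydro-1-benzofuran-4,6-dicarboxylate
Product: 13 (3aR,7aR)-3a-farnesyl-3,3a,4,6,7,7a-hexahydro-1-benzofuran-2,5-dione
Conditions: LiCl, H2O, DMSO, 130 °C
Reagents that add atoms: none
Why: Krapcho dealkoxycarbonylation: chloride demethylates both β-keto esters by SN2 attack at the methyl groups and the β-keto carboxylates lose CO2, under neutral conditions that should leave the lactone, the chain alkenes and the two ring-fusion stereocentres (C3a is quaternary, C7a is not α to a carbonyl) unchanged.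

**Step 6**
Reactants: 13 (3aR,7aR)-3a-farnesyl-3,3a,4,6,7,7a-hexahydro-1-benzofuran-2,5-dione
Product: 14 (3aR,7aR)-3a-farnesyl-3a,7a-dihydro-1-benzofuran-2,5(3H,4H)-dione (CNP0400313.1)
Conditions: 2-iodoxybenzoic acid (IBX), DMSO, 70 °C
Reagents that add atoms: none
Why: Dehydrogenation of a ketone with IBX (enolisation, ligation to iodine, loss of the β-hydrogen) can remove hydrogen only from C6 and C7 because C4 lies next to the quaternary C3a, so the enone regiochemistry is fixed by the substrate, over-oxidation to a dienone or phenol is impossible, and the ring-fusion stereocentres are not touched.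

**Compound list**
1 | (2E,6E)-farnesyl bromide, (2E,6E)-1-bromo-3,7,11-trimethyldodeca-2,6,10-triene | CC(C)=CCC/C(C)=C/CC/C(C)=C/CBr | starting material
2 | 3-bromo-2-methylfuran | Cc1occc1Br | starting material
3 | (2-methylfuran-3-yl)lithium | [Li]c1ccoc1C | intermediate
4 | 3-farnesyl-2-methylfuran | CC(C)=CCC/C(C)=C/CC/C(C)=C/Cc1ccoc1C | intermediate
5 | 6-farnesyl-1-methyl-2,3,7-trioxabicyclo[2.2.1]hept-5-ene (furan endoperoxide, racemic) | CC(C)=CCC/C(C)=C/CC/C(C)=C/CC1=CC2OOC1(C)O2 | intermediate
6 | 4-farnesyl-5-hydroxy-5-methylfuran-2(5H)-one (racemic) | CC(C)=CCC/C(C)=C/CC/C(C)=C/CC1=CC(=O)OC1(C)O | intermediate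
7 | 3-farnesyl-2-methyl-5-oxo-2,5-dihydrofuran-2-yl trifluoroacetate (racemic) | CC(C)=CCC/C(C)=C/CC/C(C)=C/CC1=CC(=O)OC1(C)OC(=O)C(F)(F)F | intermediate
8 | 4-farnesyl-5-methylidenefuran-2(5H)-one | CC(C)=CCC/C(C)=C/CC/C(C)=C/CC1=CC(=O)OC1=C | intermediate
9 | dimethyl 3-oxopentanedioate | COC(=O)CC(=O)CC(=O)OC | starting material
10 | dimethyl 2-[(3-farnesyl-5-hydroxyfuran-2-yl)methyl]-3-oxopentanedioate | CC(C)=CCC/C(C)=C/CC/C(C)=C/Cc1cc(O)oc1CC(C(=O)OC)C(=O)CC(=O)OC | intermediate
11 | dimethyl 2-[(3-farnesyl-5-oxo-2,5-dihydrofuran-2-yl)methyl]-3-oxopentanedioate (ring carbon racemic and interconverting) | CC(C)=CCC/C(C)=C/CC/C(C)=C/CC1=CC(=O)OC1CC(C(=O)OC)C(=O)CC(=O)OC | intermediate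
12 | dimethyl (3aS,7aR)-3a-farnesyl-2,5-dioxooctahydro-1-benzofuran-4,6-dicarboxylate (cis-fused; same spatial arrangement as 13 and 14, the C3a descriptor changes only because C4 outranks C3; C4/C6 epimers) | CC(C)=CCC/C(C)=C/CC/C(C)=C/C[C@]12C(C(=O)OC)C(=O)C(C(=O)OC)C[C@H]1OC(=O)C2 | intermediate
13 | (3aR,7aR)-3a-farnesyl-3,3a,4,6,7,7a-hexahydro-1-benzofuran-2,5-dione (cis-fused) | CC(C)=CCC/C(C)=C/CC/C(C)=C/C[C@]12CC(=O)CC[C@H]1OC(=O)C2 | intermediate
14 | (3aR,7aR)-3a-[(2E,6E)-3,7,11-trimethyldodeca-2,6,10-trien-1-yl]-3a,7a-dihydro-1-benzofuran-2,5(3H,4H)-dione | CC(C)=CCC/C(C)=C/CC/C(C)=C/C[C@]12CC(=O)C=C[C@H]1OC(=O)C2 | target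

Total step count: 6. Longest linear sequence: 6 steps.

**Steps most likely to fail**

Step 4 (bears the label). What may go wrong: the catalyst may discriminate poorly between the two interconverting butenolide enantiomers, or ring closure at the fully substituted C3a may be slower than oligomerisation of the ylidene lactone. The fallback uses known reaction types only, gives up the annulation, sets out from 1 and comes back to the route at 14. Commercial 1,4-dioxaspiro[4.5]dec-6-en-8-one is deprotonated at C9 (LiN(i-Pr)2, THF, −78 °C; the ketal carbon blocks the other side) and alkylated with 1 to give 9-farnesyl-1,4-dioxaspiro[4.5]dec-6-en-8-one F1. A second deprotonation at the same carbon and alkylation with methyl bromoacetate should give the racemic quaternary keto ester methyl 2-(9-farnesyl-8-oxo-1,4-dioxaspiro[4.5]dec-6-en-9-yl)acetate F2. Reagent-controlled CBS reduction (Me-CBS oxazaborolidine, catecholborane, −78 °C, the catalyst enantiomer that gives the 8R carbinol) turns the two enantiomers of F2 into methyl 2-[(8R,9R)-9-farnesyl-8-hydroxy-1,4-dioxaspiro[4.5]dec-6-en-9-yl]acetate F3 and methyl 2-[(8R,9S)-9-farnesyl-8-hydroxy-1,4-dioxaspiro[4.5]dec-6-en-9-yl]acetate F4. Only F3 has the hydroxyl and the acetate arm cis, so it alone closes (PPTS cat.) to the cis-fused lactone (3aR,7aR)-3a-farnesyl-3a,4-dihydro-3H-spiro[1-benzofuran-5,2′-[1,3]dioxolan]-2(7aH)-one F5, and F4 is removed by chromatography. Mild hydrolysis of the dioxolane (PPTS, wet acetone) uncovers the C5 ketone in conjugation with C6=C7 and gives 14.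

Step 2. What may go wrong: ene-type photooxygenation of the trisubstituted chain alkenes may compete with cycloaddition to the furan, or the endoperoxide may fragment along another path. The fallback sets out from 4 and comes back at 8, passing by 6 and therefore also by step 3. Compound 4 is lithiated at its free α-position (n-BuLi, THF, 0 °C), borylated (B(OMe)3) and oxidised (H2O2) to 4-farnesyl-5-methylfuran-2(5H)-one F6. Silylation (TBSOTf, Et3N) converts F6 and any double-bond isomer into tert-butyl[(4-farnesyl-5-methylfuran-2-yl)oxy]dimethylsilane F7. γ-Bromination (NBS, THF, −78 °C; the silyloxyfuran should react far faster than the chain alkenes) gives 5-bromo-4-farnesyl-5-methylfuran-2(5H)-one F8, and dehydrobromination with Et3N gives 8.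

Step 6. What may go wrong: oxidation at allylic positions of the chain may compete, or conversion may stay incomplete at the temperature the hypervalent iodine reagent needs. The fallback (Saegusa–Ito sequence) sets out from 13 and comes back at 14. Kinetic enolisation (LiN(i-Pr)2, TMSCl, THF, −78 °C) gives (3aR,7aR)-3a-farnesyl-5-[(trimethylsilyl)oxy]-3a,4,7,7a-tetrahydro-1-benzofuran-2(3H)-one F9; the regioisomeric enol ether toward C4 cannot eliminate and reverts to 13. Treatment of F9 with Pd(OAc)2 in MeCN at rt gives 14.

**Further compounds**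
F1 | step 4 | 9-farnesyl-1,4-dioxaspiro[4.5]dec-6-en-8-one (racemic) | CC(C)=CCC/C(C)=C/CC/C(C)=C/CC1CC2(OCCO2)C=CC1=O
F2 | step 4 | methyl 2-(9-farnesyl-8-oxo-1,4-dioxaspiro[4.5]dec-6-en-9-yl)acetate (racemic) | CC(C)=CCC/C(C)=C/CC/C(C)=C/CC1(CC(=O)OC)CC2(OCCO2)C=CC1=O
F3 | step 4 | methyl 2-[(8R,9R)-9-farnesyl-8-hydroxy-1,4-dioxaspiro[4.5]dec-6-en-9-yl]acetate | CC(C)=CCC/C(C)=C/CC/C(C)=C/C[C@]1(CC(=O)OC)CC2(OCCO2)C=C[C@H]1O
F4 | step 4 | methyl 2-[(8R,9S)-9-farnesyl-8-hydroxy-1,4-dioxaspiro[4.5]dec-6-en-9-yl]acetate | CC(C)=CCC/C(C)=C/CC/C(C)=C/C[C@@]1(CC(=O)OC)CC2(OCCO2)C=C[C@H]1O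
F5 | step 4 | (3aR,7aR)-3a-farnesyl-3a,4-dihydro-3H-spiro[1-benzofuran-5,2′-[1,3]dioxolan]-2(7aH)-one | CC(C)=CCC/C(C)=C/CC/C(C)=C/C[C@]12CC3(OCCO3)C=C[C@H]1OC(=O)C2
F6 | step 2 | 4-farnesyl-5-methylfuran-2(5H)-one (racemic) | CC(C)=CCC/C(C)=C/CC/C(C)=C/CC1=CC(=O)OC1C
F7 | step 2 | tert-butyl[(4-farnesyl-5-methylfuran-2-yl)oxy]dimethylsilane | CC(C)=CCC/C(C)=C/CC/C(C)=C/Cc1cc(O[Si](C)(C)C(C)(C)C)oc1C
F8 | step 2 | 5-bromo-4-farnesyl-5-methylfuran-2(5H)-one (racemic) | CC(C)=CCC/C(C)=C/CC/C(C)=C/CC1=CC(=O)OC1(C)Br
F9 | step 6 | (3aR,7aR)-3a-farnesyl-5-[(trimethylsilyl)oxy]-3a,4,7,7a-tetrahydro-1-benzofuran-2(3H)-one | CC(C)=CCC/C(C)=C/CC/C(C)=C/C[C@]12CC(O[Si](C)(C)C)=CC[C@H]1OC(=O)C2
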